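Locants: rings A (benzo), C (pyran: O1, C2, C3, C4) and B (aryl at C2) form the upper flavan unit. Rings D, F and E are the corresponding rings of the lower unit. A ring letter in brackets after a locant names the unit, for example C8(D).

## Analysis of the target

- **Identity.** The target 14 is (−)-epiafzelechin 3-O-gallate-(4β→8)-(−)-epicatechin 3-O-gallate. Two flavan units are joined by one C–C bond from C4(C) to C8(D), and each C3 oxygen carries a galloyl ester.
- **Stereocentres.** There are five: C2, C3 and C4 of ring C (2R,3R,4R) and C2 and C3 of ring F (2R,3R). Both pyran rings are 2,3-cis, and ring C is also 3,4-trans.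
- **The feature the route is built on.** On ring C, ring B at C2 and the ester oxygen at C3 lie on one face (α). H-2, H-3 and the C4(C)–C8(D) bond all lie on the other face (β).
- **Why C4(C) is special.** C4(C) is bonded to C4a of ring A, and O1, O5 and O7 stand ortho, ortho and para to C4a. A C3=C4 double bond that carries oxygen at C3 is therefore a masked C4 cation. Adding H to C3 and ring D to C4 from the face opposite ring B gives exactly the required pattern.
- **Sensitive groups.** The thirteen free phenols (one catechol, two pyrogallols, two phloroglucinol-type rings) are prone to oxidation. Base epimerises C2 and cleaves or shifts the esters. Acid breaks the interflavan bond.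
- **What makes it hard.**
  - The 2,3-cis arrangement is not the one that ring closure normally gives.
  - The interflavan bond must form once only, at C8(D) rather than C6(D), and from the β face.
  - The upper unit is not a cheap natural monomer and has to be built as a single enantiomer.

## Retrosynthetic reasoning

**14 from 13.** The thirteen O–benzyl bonds are cut last. One neutral, reductive operation frees all phenols. This is the only kind of final step that the oxidation-, base- and acid-sensitive 14 tolerates.

**13 from 11 and 12.** The two acyl–oxygen bonds at C3(C) and C3(F) are cut together. The esters are identical, so one double esterification of diol 11 with acid 12 installs both. This also lets the lower unit enter as the simple alcohol 8, and lets C3(C) carry a small acyl group while the skeleton is joined.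

**11 from 6 and 8 (through 9 and 10).** Two bonds are cut at once: C4(C)–C8(D) and C3(C)–H.
- The precursor 6 is a flat 2H-chromene with a C3=C4 enol formate and only one stereocentre, C2.
- In the forward sense an acid must place a proton on C3 from the β face to give cation 9.
- Ring D of 8 must then bond to C4 from the same face to give 10, and mild methanolysis of the formate gives 11.
- The cut is made here because both new bonds lie opposite ring B, so C2 alone can control C3 and C4.
- What is gained: no leaving group at C4, no separate construction or correction of the 2,3-cis alcohol, and a precursor three steps from simple aldehydes.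

**6 from 5.** The C3–O bond is traced back to a C3–CHO bond. One oxygen atom is inserted between C3 and the formyl carbon of enal 5. This makes the enol ester regiospecifically at C3=C4, without passing through a ketone whose C2–H would be acidic and configurationally labile.

**5 from 2 and 4.** Ring C is opened at O1–C2 and at C3–C4. Salicylaldehyde 2 supplies ring A, O1 and C4. Enal 4 supplies C2, C3, ring B and the formyl group. The forward reaction closes ring C in one catalytic asymmetric operation and sets C2, the stereocentre from which C3 and C4 follow.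

**2 from 1, 4 from 3, 8 from 7.** These are protecting-group and two-carbon homologation steps from commercial compounds. The two stereocentres of ring F are bought with 7.

## Alternatives that were turned down

**Alternative 1:** the textbook disconnection. Only C4(C)–C8(D) is cut, from a finished upper monomer.
- Forward key step: Lewis-acid ionisation of the 4β-(2-ethoxyethoxy) ether A1 and capture of the cation by 8.
- The coupling itself is reliable, but A1 already holds all three stereocentres of ring C plus a leaving group.
- Reaching A1 needs an asymmetric dihydroxylation and cyclisation that favour the 2,3-trans alcohol, then an oxidation–reduction pair to invert C3, an esterification, and a benzylic C–H oxidation at C4.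
- C3 is thus set, erased and set again, and C4 is oxidised only to be ionised.
- The upper half alone costs about twice the steps of the chosen route, and the key step sets only one stereocentre.

**Alternative 2:** C4(C)–C8(D) is cut at the flavylium oxidation level.
- Forward key step: addition of C8(D) of 8 to C4 of the flat cation A2 to give the 4-aryl-flav-2-ene A3. The C2=C3 enol ester is then reduced by catalytic or ionic hydrogenation.
- A2 is very short to make. However, the target needs H-2 and H-3 on the β face, the face that carries the bulky ring D in A3.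
- A catalyst surface, a proton or a hydride would all approach from the open α face, which leads to the all-cis isomer A4.
- In addition, only the remote stereocentres of ring F control the face of the flat A2 in the C–C bond formation.

**Alternative 3:** O1–C2 and C3–C4 of ring C are cut in a hetero-Diels–Alder sense.
- Forward key step: loss of water from benzhydrol A5 gives a heterodiene (O=C8a–C4a=C4, with ring D on C4), which adds to the Z-enol gallate A6. This would close ring C and set C2, C3 and C4 at once, from either carbinol epimer.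
- The required 2,4-trans product needs either an exo approach or the inward geometry at C4. The flanking 5-benzyloxy group and carbonyl oxygen give no clear preference.
- The strongly stabilised heterodiene and the weakly nucleophilic A6 make a stepwise path likely. In that path the galloyl carbonyl captures the C2 benzylic cation, and closure with inversion gives 2,3-trans.
- Facial control would again rest on remote centres.

Key step: step 6

Assumption: α is the face of ring C that carries ring B and β the opposite face. The sense of induction in step 3 is taken from the usual shielding model of the catalyst, and the mirror-image catalyst would be used should the opposite sense be found.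

## Steps

Step 1
Reactants: 1 2,4,6-trihydroxybenzaldehyde
Product: 2 2,4-bis(benzyloxy)-6-hydroxybenzaldehyde
Conditions: BnBr (2.05 equiv), K2CO3 (2.2 equiv), DMF, 0 °C to rt
Reagents that add atoms: benzyl bromide, BrCc1ccccc1
Why: Williamson etherification; the 4-OH and one of the two equivalent ortho-OH groups react, while the remaining ortho-OH is held in a strong hydrogen bond to the formyl oxygen and is far less nucleophilic, so two equivalents of halide should stop at the dibenzyl ether.

Step 2
Reactants: 3 4-(benzyloxy)benzaldehyde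
Product: 4 (E)-3-[4-(benzyloxy)phenyl]prop-2-enal
Conditions: Ph3P=CHCHO (1.1 equiv), toluene, 80 °C
Reagents that add atoms: (triphenylphosphoranylidene)acetaldehyde, O=CC=P(c1ccccc1)(c1ccccc1)c1ccccc1
Why: Wittig olefination with a stabilised formyl ylide, which should give the E-enal; the benzyl ether is inert and a small excess of ylide limits a second homologation.

Step 3
Reactants: 2 2,4-bis(benzyloxy)-6-hydroxybenzaldehyde; 4 (E)-3-[4-(benzyloxy)phenyl]prop-2-enal
Product: 5 (2R)-5,7-bis(benzyloxy)-2-[4-(benzyloxy)phenyl]-2H-chromene-3-carbaldehyde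
Conditions: (S)-2-[diphenyl(trimethylsilyloxy)methyl]pyrrolidine (20 mol %), 2-nitrobenzoic acid (20 mol %), 4 Å MS, toluene, rt
Reagents that add atoms: none
Why: Domino oxa-Michael/aldol condensation under iminium–enamine catalysis, a known route from salicylaldehydes and cinnamaldehydes to 2-aryl-2H-chromene-3-carbaldehydes: the phenol oxygen of 2 adds to Cβ of the iminium ion of 4 (O1–C2), the enamine attacks the formyl group of 2 (C3–C4) and loss of water gives the enal. The CPh2(OSiMe3) group of the S catalyst covers the Re face of Cβ in the E,s-trans iminium ion, so O1 should arrive on the Si face, which corresponds to 2R.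

Step 4
Reactants: 5 (2R)-5,7-bis(benzyloxy)-2-[4-(benzyloxy)phenyl]-2H-chromene-3-carbaldehyde
Product: 6 (2R)-5,7-bis(benzyloxy)-2-[4-(benzyloxy)phenyl]-2H-chromen-3-yl formate
Conditions: 30% aq H2O2 (1.5 equiv), bis(2-nitrophenyl) diselenide (3 mol %), CH2Cl2, rt
Reagents that add atoms: hydrogen peroxide, OO
Why: Baeyer–Villiger oxidation of an α-substituted cinnamaldehyde-type enal by the perseleninic acid formed in the flask, a known way to vinyl formates: the electron-rich alkenyl carbon C3 migrates in preference to H, so one oxygen atom is inserted between C3 and the formyl carbon and the double bond stays at C3=C4. C2 is not touched, and the selenium system is chosen because it attacks the C=O group rather than C=C bonds.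

Step 5
Reactants: 7 (−)-epicatechin
Product: 8 5,7,3',4'-tetra-O-benzyl-(−)-epicatechin
Conditions: BnBr (4.4 equiv), K2CO3 (5 equiv), DMF, Ar, −10 °C to rt
Reagents that add atoms: benzyl bromide, BrCc1ccccc1
Why: Williamson etherification of the four phenols; carbonate does not deprotonate the secondary C3–OH, and low temperature with exclusion of air limits base-induced C2 epimerisation and oxidation of the catechol.

Step 6
Reactants: 6 (2R)-5,7-bis(benzyloxy)-2-[4-(benzyloxy)phenyl]-2H-chromen-3-yl formate; 8 5,7,3',4'-tetra-O-benzyl-(−)-epicatechin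
Product: 11 5,7,4'-tri-O-benzyl-(−)-epiafzelechin-(4β→8)-5,7,3',4'-tetra-O-benzyl-(−)-epicatechin, via benzylic cation 9 (not isolated), via formate ester 10 (not isolated)
Conditions: 8 (3 equiv), Tf2NH (10 mol %), 4 Å MS, CH2Cl2, −60 to −30 °C, slow addition of 6; Et3N; then K2CO3 (0.2 equiv), MeOH–THF, 0 °C
Reagents that add atoms: none
Why: Proposed new method: the acid protonates the enol formate of 6 at C3 and not at C4, because only then does the charge arrive at C4, where O1, 5-OBn and 7-OBn of ring A stabilise it far better than a formyloxy group could stabilise a C3 cation; C8(D) of 8 then attacks cation 9 and loss of the arene proton returns the acid, so the step is a catalytic, redox-neutral Markovnikov hydroarylation without a leaving group. The closest known reaction types are the acid-catalysed hydroarylation of styrenes and flav-3-enes by electron-rich arenes and the Lewis-acid substitution of 4-alkoxyflavan-3-ols, which runs through the same kind of C4 cation; new is that an enol ester is the cation source and that the protonation itself creates a stereocentre. C3: allylic 1,2-strain with the C3 oxygen forces ring B at C2 into the pseudoaxial position on the α face of the nearly flat chromene, so the proton should arrive on the β face, which places H-3 β and the formyloxy group α (2,3-cis). C4: in 9 the formyloxy group is pseudoaxial on the α face and can bridge to C4 through its carbonyl oxygen, and ring B lies on the same face, so ring D should bond from the β face (3,4-trans, 4β). No ring is closed; C3–H and C4(C)–C8(D) are formed as a net syn addition on the face opposite to the only stereocentre present. Site selectivity in 8 (C8 over C6 and over the free C3–OH) rests on the general preference of benzylated flavan-3-ols for substitution at C8 and on the reversibility of O-alkylation under acid. Cross-coupling is favoured over self-alkylation of 6, over chain growth on ring A of 10 and over hydride transfer from C2–H of 6 to 9 by the excess of 8 and the slow addition of 6 at low temperature, so that 9 meets little 6. The catalytic methanolysis in the same flask removes only the formate, since all phenols are benzylated and no acidic C–H is present.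

Step 7
Reactants: 11 5,7,4'-tri-O-benzyl-(−)-epiafzelechin-(4β→8)-5,7,3',4'-tetra-O-benzyl-(−)-epicatechin; 12 3,4,5-tris(benzyloxy)benzoic acid
Product: 13 trideca-O-benzyl ether of (−)-epiafzelechin 3-O-gallate-(4β→8)-(−)-epicatechin 3-O-gallate
Conditions: 12 (4 equiv), DCC (4 equiv), DMAP (1 equiv), CH2Cl2, rt
Reagents that add atoms: none
Why: Steglich esterification of both secondary alcohols in one operation, a reaction type established for benzylated flavan-3-ol dimers; no C–O bond at a stereocentre is broken, so all five configurations are kept.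

Step 8
Reactants: 13 trideca-O-benzyl ether of (−)-epiafzelechin 3-O-gallate-(4β→8)-(−)-epicatechin 3-O-gallate
Product: 14 (−)-epiafzelechin 3-O-gallate-(4β→8)-(−)-epicatechin 3-O-gallate
Conditions: H2 (1 atm), 20% Pd(OH)2/C, THF–MeOH–H2O, rt; filtration and lyophilisation under Ar
Reagents that add atoms: none
Why: Hydrogenolysis of all thirteen benzyl aryl ethers under neutral conditions; the esters, the cyclic C2–O1 ethers and the interflavan bond are normally left intact by this catalyst at ambient pressure, and no stereocentre is involved.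

## Compound list

1 | 2,4,6-trihydroxybenzaldehyde | O=Cc1c(O)cc(O)cc1O | starting material
2 | 2,4-bis(benzyloxy)-6-hydroxybenzaldehyde | O=Cc1c(O)cc(OCc2ccccc2)cc1OCc1ccccc1 | intermediate
3 | 4-(benzyloxy)benzaldehyde | O=Cc1ccc(OCc2ccccc2)cc1 | starting material
4 | (E)-3-[4-(benzyloxy)phenyl]prop-2-enal | O=C/C=C/c1ccc(OCc2ccccc2)cc1 | intermediate
5 | (2R)-5,7-bis(benzyloxy)-2-[4-(benzyloxy)phenyl]-2H-chromene-3-carbaldehyde | O=CC1=Cc2c(OCc3ccccc3)cc(OCc3ccccc3)cc2O[C@@H]1c1ccc(OCc2ccccc2)cc1 | intermediate
6 | (2R)-5,7-bis(benzyloxy)-2-[4-(benzyloxy)phenyl]-2H-chromen-3-yl formate | O=COC1=Cc2c(OCc3ccccc3)cc(OCc3ccccc3)cc2O[C@@H]1c1ccc(OCc2ccccc2)cc1 | intermediate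
7 | (−)-epicatechin, (2R,3R)-2-(3,4-dihydroxyphenyl)chromane-3,5,7-triol | O[C@@H]1Cc2c(O)cc(O)cc2O[C@@H]1c1ccc(O)c(O)c1 | starting material
8 | 5,7,3',4'-tetra-O-benzyl-(−)-epicatechin | O[C@@H]1Cc2c(OCc3ccccc3)cc(OCc3ccccc3)cc2O[C@@H]1c1ccc(OCc2ccccc2)c(OCc2ccccc2)c1 | intermediate
9 | (2R,3R)-5,7-bis(benzyloxy)-2-[4-(benzyloxy)phenyl]-3-(formyloxy)chroman-4-ylium, 2,3-cis C4 cation (bistriflimide ion pair, formyl oxygen bridging on the α face) | O=CO[C@@H]1[CH+]c2c(OCc3ccccc3)cc(OCc3ccccc3)cc2O[C@@H]1c1ccc(OCc2ccccc2)cc1 | intermediate
10 | 5,7,4'-tri-O-benzyl-3-O-formyl-(−)-epiafzelechin-(4β→8)-5,7,3',4'-tetra-O-benzyl-(−)-epicatechin | O=CO[C@@H]1[C@@H](c2c(OCc3ccccc3)cc(OCc3ccccc3)c3c2O[C@H](c2ccc(OCc4ccccc4)c(OCc4ccccc4)c2)[C@H](O)C3)c2c(OCc3ccccc3)cc(OCc3ccccc3)cc2O[C@@H]1c1ccc(OCc2ccccc2)cc1 | intermediate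
11 | 5,7,4'-tri-O-benzyl-(−)-epiafzelechin-(4β→8)-5,7,3',4'-tetra-O-benzyl-(−)-epicatechin (diol) | O[C@@H]1[C@@H](c2c(OCc3ccccc3)cc(OCc3ccccc3)c3c2O[C@H](c2ccc(OCc4ccccc4)c(OCc4ccccc4)c2)[C@H](O)C3)c2c(OCc3ccccc3)cc(OCc3ccccc3)cc2O[C@@H]1c1ccc(OCc2ccccc2)cc1 | intermediate
12 | 3,4,5-tris(benzyloxy)benzoic acid | O=C(O)c1cc(OCc2ccccc2)c(OCc2ccccc2)c(OCc2ccccc2)c1 | starting material
13 | trideca-O-benzyl ether of (−)-epiafzelechin 3-O-gallate-(4β→8)-(−)-epicatechin 3-O-gallate | O=C(O[C@@H]1[C@@H](c2c(OCc3ccccc3)cc(OCc3ccccc3)c3c2O[C@H](c2ccc(OCc4ccccc4)c(OCc4ccccc4)c2)[C@H](OC(=O)c2cc(OCc4ccccc4)c(OCc4ccccc4)c(OCc4ccccc4)c2)C3)c2c(OCc3ccccc3)cc(OCc3ccccc3)cc2O[C@@H]1c1ccc(OCc2ccccc2)cc1)c1cc(OCc2ccccc2)c(OCc2ccccc2)c(OCc2ccccc2)c1 | intermediate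
14 | (−)-epiafzelechin 3-O-gallate-(4β→8)-(−)-epicatechin 3-O-gallate (CNP0291968.1) | O=C(O[C@@H]1[C@@H](c2c(O)cc(O)c3c2O[C@H](c2ccc(O)c(O)c2)[C@H](OC(=O)c2cc(O)c(O)c(O)c2)C3)c2c(O)cc(O)cc2O[C@@H]1c1ccc(O)cc1)c1cc(O)c(O)c(O)c1 | target

## Step count and least certain steps

Total step count: 8. Longest linear sequence: 6 (steps 1, 3, 4, 6, 7, 8).

**Step 6 (key step, proposed new method).** Several processes could compete with the planned addition:
- hydride transfer from C2–H of unreacted 6 to cation 9 (disproportionation of the chromene);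
- self-alkylation of 6 and further chain growth on ring A of the product;
- cleavage of the enol formate by traces of water;
- loss of facial selectivity in the protonation if it becomes reversible at higher temperature;
- partial attack at C6(D).

Fallback, with known chemistry only: it sets out from 6 and returns at 11. Brief methanolysis of 6 (KHCO3, MeOH–THF, 0 °C) gives (2R)-5,7-bis(benzyloxy)-2-[4-(benzyloxy)phenyl]chroman-3-one F1. A bulky hydride (L-Selectride, THF, −78 °C) attacks F1 opposite ring B and gives 5,7,4'-tri-O-benzyl-(−)-epiafzelechin F2. Benzylic oxidation with DDQ in the presence of 2-ethoxyethanol gives the 4β-(2-ethoxyethoxy) ether F3. Ionisation of F3 with TMSOTf at −78 °C in the presence of an excess of 8 gives 11.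

**Step 4.** Three processes could interfere:
- further oxidation of the electron-rich enol formate (epoxidation of C3=C4);
- migration of H instead of C3 in the peroxide adduct;
- hydrolysis of the formate in the two-phase medium, followed by epimerisation at C2.

Fallback: it sets out from 5 and returns at 11, replacing the oxygen insertion by a nitrogen insertion. Pinnick oxidation of 5 gives the (2R)-2H-chromene-3-carboxylic acid F4. Curtius rearrangement (DPPA, Et3N, toluene, 85 °C) gives the vinyl isocyanate F5. Dilute aqueous acid in the same flask hydrolyses F5 to the ketone F1, which follows the fallback of step 6 through F2 and F3 to 11.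

**Step 3.** Three processes could interfere:
- slow aldol closure onto the electron-rich, doubly ortho-substituted formyl group of 2;
- reversal of the oxa-Michael addition;
- erosion of the configuration at C2 through dienamine formation from the product.

Fallback: it sets out from 2 and 4 and returns at 11, moving stereocontrol from catalysis to a late separation. The same domino reaction with pyrrolidine gives the racemic aldehyde F6, and step 4 gives the racemic enol formate F7. In step 6 enantiopure 8 turns the two enantiomers into two diastereomers, 11 and 5,7,4'-tri-O-benzyl-ent-epiafzelechin-(4α→8)-5,7,3',4'-tetra-O-benzyl-(−)-epicatechin F8. These are separated by chromatography, at the price of half of the short upper fragment.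

**Step 7.** The most likely problem is incomplete acylation of the axial C3(C)–OH, which is flanked by ring B and ring D. Fallback: it sets out from 6, 8 and 12 and returns at 13, placing both gallates before the skeleton is joined.
- Acid 12 is converted with oxalyl chloride into 3,4,5-tris(benzyloxy)benzoyl chloride F9.
- KOt-Bu (THF, −78 °C) cleaves the formate of 6 to the regiodefined potassium enolate. O-Acylation of the enolate with F9 gives the enol gallate F10.
- Steglich esterification of 8 with 12 gives hepta-O-benzyl-(−)-epicatechin 3-O-gallate F11.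
- The conditions of step 6, without the methanolysis, join F10 and F11 directly to 13.

## Further compounds

F1 | step 6 | (2R)-5,7-bis(benzyloxy)-2-[4-(benzyloxy)phenyl]chroman-3-one | O=C1Cc2c(OCc3ccccc3)cc(OCc3ccccc3)cc2O[C@@H]1c1ccc(OCc2ccccc2)cc1
F2 | step 6 | 5,7,4'-tri-O-benzyl-(−)-epiafzelechin | O[C@@H]1Cc2c(OCc3ccccc3)cc(OCc3ccccc3)cc2O[C@@H]1c1ccc(OCc2ccccc2)cc1
F3 | step 6 | 5,7,4'-tri-O-benzyl-4β-(2-ethoxyethoxy)-(−)-epiafzelechin | O[C@@H]1[C@@H](OCCOCC)c2c(OCc3ccccc3)cc(OCc3ccccc3)cc2O[C@@H]1c1ccc(OCc2ccccc2)cc1
F4 | step 4 | (2R)-5,7-bis(benzyloxy)-2-[4-(benzyloxy)phenyl]-2H-chromene-3-carboxylic acid | O=C(O)C1=Cc2c(OCc3ccccc3)cc(OCc3ccccc3)cc2O[C@@H]1c1ccc(OCc2ccccc2)cc1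
F5 | step 4 | (2R)-5,7-bis(benzyloxy)-2-[4-(benzyloxy)phenyl]-3-isocyanato-2H-chromene | O=C=NC1=Cc2c(OCc3ccccc3)cc(OCc3ccccc3)cc2O[C@@H]1c1ccc(OCc2ccccc2)cc1
F6 | step 3 | racemic 5,7-bis(benzyloxy)-2-[4-(benzyloxy)phenyl]-2H-chromene-3-carbaldehyde | O=CC1=Cc2c(OCc3ccccc3)cc(OCc3ccccc3)cc2OC1c1ccc(OCc2ccccc2)cc1
F7 | step 3 | racemic 5,7-bis(benzyloxy)-2-[4-(benzyloxy)phenyl]-2H-chromen-3-yl formate | O=COC1=Cc2c(OCc3ccccc3)cc(OCc3ccccc3)cc2OC1c1ccc(OCc2ccccc2)cc1
F8 | step 3 | 5,7,4'-tri-O-benzyl-ent-epiafzelechin-(4α→8)-5,7,3',4'-tetra-O-benzyl-(−)-epicatechin | O[C@H]1[C@H](c2c(OCc3ccccc3)cc(OCc3ccccc3)c3c2O[C@H](c2ccc(OCc4ccccc4)c(OCc4ccccc4)c2)[C@H](O)C3)c2c(OCc3ccccc3)cc(OCc3ccccc3)cc2O[C@H]1c1ccc(OCc2ccccc2)cc1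
F9 | step 7 | 3,4,5-tris(benzyloxy)benzoyl chloride | O=C(Cl)c1cc(OCc2ccccc2)c(OCc2ccccc2)c(OCc2ccccc2)c1
F10 | step 7 | (2R)-5,7-bis(benzyloxy)-2-[4-(benzyloxy)phenyl]-2H-chromen-3-yl 3,4,5-tris(benzyloxy)benzoate | O=C(OC1=Cc2c(OCc3ccccc3)cc(OCc3ccccc3)cc2O[C@@H]1c1ccc(OCc2ccccc2)cc1)c1cc(OCc2ccccc2)c(OCc2ccccc2)c(OCc2ccccc2)c1
F11 | step 7 | hepta-O-benzyl-(−)-epicatechin 3-O-gallate | O=C(O[C@@H]1Cc2c(OCc3ccccc3)cc(OCc3ccccc3)cc2O[C@@H]1c1ccc(OCc2ccccc2)c(OCc2ccccc2)c1)c1cc(OCc2ccccc2)c(OCc2ccccc2)c(OCc2ccccc2)c1
A1 | alternative 1 | 5,7,4'-tri-O-benzyl-4β-(2-ethoxyethoxy)-(−)-epiafzelechin 3-O-[3,4,5-tris(benzyloxy)benzoate] | O=C(O[C@@H]1[C@@H](OCCOCC)c2c(OCc3ccccc3)cc(OCc3ccccc3)cc2O[C@@H]1c1ccc(OCc2ccccc2)cc1)c1cc(OCc2ccccc2)c(OCc2ccccc2)c(OCc2ccccc2)c1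
A2 | alternative 2 | 5,7-bis(benzyloxy)-2-[4-(benzyloxy)phenyl]-3-{[3,4,5-tris(benzyloxy)benzoyl]oxy}chromenylium | O=C(Oc1cc2c(OCc3ccccc3)cc(OCc3ccccc3)cc2[o+]c1-c1ccc(OCc2ccccc2)cc1)c1cc(OCc2ccccc2)c(OCc2ccccc2)c(OCc2ccccc2)c1
A3 | alternative 2 | 4β-[tetra-O-benzyl-(−)-epicatechin-8-yl]-5,7-bis(benzyloxy)-2-[4-(benzyloxy)phenyl]-4H-chromen-3-yl 3,4,5-tris(benzyloxy)benzoate | O=C(OC1=C(c2ccc(OCc3ccccc3)cc2)Oc2cc(OCc3ccccc3)cc(OCc3ccccc3)c2[C@@H]1c1c(OCc2ccccc2)cc(OCc2ccccc2)c2c1O[C@H](c1ccc(OCc3ccccc3)c(OCc3ccccc3)c1)[C@H](O)C2)c1cc(OCc2ccccc2)c(OCc2ccccc2)c(OCc2ccccc2)c1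
A4 | alternative 2 | 2,3-cis-3,4-cis (all-cis ring C) isomer of the benzylated upper gallate dimer | O=C(O[C@H]1[C@@H](c2c(OCc3ccccc3)cc(OCc3ccccc3)c3c2O[C@H](c2ccc(OCc4ccccc4)c(OCc4ccccc4)c2)[C@H](O)C3)c2c(OCc3ccccc3)cc(OCc3ccccc3)cc2O[C@H]1c1ccc(OCc2ccccc2)cc1)c1cc(OCc2ccccc2)c(OCc2ccccc2)c(OCc2ccccc2)c1
A5 | alternative 3 | 8-{[2,4-bis(benzyloxy)-6-hydroxyphenyl](hydroxy)methyl}-hepta-O-benzyl-(−)-epicatechin 3-O-gallate (both carbinol epimers) | OC(c1c(O)cc(OCc2ccccc2)cc1OCc1ccccc1)c1c(OCc2ccccc2)cc(OCc2ccccc2)c2c1O[C@H](c1ccc(OCc3ccccc3)c(OCc3ccccc3)c1)[C@H](OC(=O)c1cc(OCc3ccccc3)c(OCc3ccccc3)c(OCc3ccccc3)c1)C2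
A6 | alternative 3 | (Z)-2-[4-(benzyloxy)phenyl]ethenyl 3,4,5-tris(benzyloxy)benzoate | O=C(O/C=C\c1ccc(OCc2ccccc2)cc1)c1cc(OCc2ccccc2)c(OCc2ccccc2)c(OCc2ccccc2)c1
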